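**Plan**

- Retrosynthesis: the five benzyl ethers come off last, and the C5–O and C7–O bonds of ring A go back to C–F. Ring C is cut at O1–C8a, the 1,3-diketone at C3–C4 (enolate acylation) and at the C2–aryl bond (aryllithium plus Weinreb amide). The dioxane ring is cut at the aryl–O bond next to the guaiacyl-bearing carbon (Cu-catalysed O-arylation) and at the bond between its two sp3 carbons (aldol).
- Forward: aryloxyacetyl imide, then syn-aldol with O-benzylvanillin, then closure of dioxane ring D on ring B, then attachment of the C2–C3 ketone chain and of the trifluorobenzoyl ring A, then closure of ring C, then fluoride-to-benzyloxide exchange and hydrogenolysis.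
- Stereochemistry: both stereocentres (benzodioxine C2 and C3, both S) are set in one Evans syn-aldol under control of (R)-4-benzyl-2-oxazolidinone. No later step breaks a bond at either carbon.
- Enabling feature: on ring A, O1 (on C8a) and the oxygens on C5 and C7 all stand ortho or para to C4a, which carries the C4 carbonyl. Each of these aryl–oxygen bonds can therefore be made by carbonyl-activated displacement of fluoride from a 2,4,6-trifluorobenzoyl unit.

Key step: step 9

Assumption: the target SMILES corresponds to (2S,3S) in 1,4-benzodioxine numbering (C2 bears CH2OH, C3 the guaiacyl ring), i.e. the (10S,11S) silybin B series; flavonoid numbering is used for rings A and C.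

**Route**

Step 1
Reactants: 1 4-bromo-2-iodophenol; 2 bromoacetic acid
Product: 3 (4-bromo-2-iodophenoxy)acetic acid
Conditions: NaOH (aq), H2O, 100 °C; then HCl to pH 1
Reagents that add atoms: none
Why: Williamson ether synthesis, in which the phenoxide displaces bromide from bromoacetate by SN2 as in the classical preparation of aryloxyacetic acids, while neither aryl halide reacts with aqueous base at this temperature.

Step 2
Reactants: 3 (4-bromo-2-iodophenoxy)acetic acid; 4 (R)-4-benzyl-1,3-oxazolidin-2-one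
Product: 6 (R)-4-benzyl-3-[(4-bromo-2-iodophenoxy)acetyl]-1,3-oxazolidin-2-one, via pivalic mixed anhydride 5 (not isolated)
Conditions: PivCl, Et3N, THF, −20 °C; then 4, LiCl, −20 °C → rt
Reagents that add atoms: none
Why: N-acylation of the oxazolidinone by the mixed-anhydride method, where the hindered pivaloyl carbonyl steers the LiCl-activated oxazolidinone onto the aryloxyacetyl carbonyl.

Step 3
Reactants: 6 (R)-4-benzyl-3-[(4-bromo-2-iodophenoxy)acetyl]-1,3-oxazolidin-2-one; 7 4-(benzyloxy)-3-methoxybenzaldehyde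
Product: 9 (R)-4-benzyl-3-{(2R,3S)-3-[4-(benzyloxy)-3-methoxyphenyl]-2-(4-bromo-2-iodophenoxy)-3-hydroxypropanoyl}-1,3-oxazolidin-2-one, via Z-dibutylboron enolate 8 (not isolated)
Conditions: Bu2BOTf, i-Pr2NEt, CH2Cl2, −78 → 0 °C; then 7, −78 → 0 °C; pH 7 buffer, MeOH, H2O2, 0 °C
Reagents that add atoms: none
Why: Evans syn-aldol reaction, in which the Z-boron enolate reacts through a chair Zimmerman–Traxler transition state on the face away from the (R)-benzyl group of the auxiliary, so both new stereocentres should be set as (2R,3S), the syn aryloxy alcohol that maps onto the trans-(2S,3S)-benzodioxane.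

Step 4
Reactants: 9 the aldol adduct
Product: 10 (1S,2S)-1-[4-(benzyloxy)-3-methoxyphenyl]-2-(4-bromo-2-iodophenoxy)propane-1,3-diol
Conditions: LiBH4, MeOH (1 equiv), THF, 0 °C
Reagents that add atoms: none
Why: reductive cleavage of the N-acyloxazolidinone with lithium borohydride, which attacks the exocyclic imide carbonyl and should give the primary alcohol without touching either stereocentre or the aryl halides, the auxiliary being recovered.

Step 5
Reactants: 10 the 1,3-diol
Product: 11 (1S,2S)-3-(benzyloxy)-1-[4-(benzyloxy)-3-methoxyphenyl]-2-(4-bromo-2-iodophenoxy)propan-1-ol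
Conditions: Ag2O, BnBr, CH2Cl2, rt, dark
Reagents that add atoms: benzyl bromide, BrCc1ccccc1
Why: silver(I) oxide-mediated Williamson benzylation under neutral conditions, which should favour the less hindered primary hydroxyl of a primary/secondary diol and leave the benzylic hydroxyl free for ring closure.

Step 6
Reactants: 11 the mono-benzyl ether
Product: 12 (2S,3S)-3-[4-(benzyloxy)-3-methoxyphenyl]-2-[(benzyloxy)methyl]-6-bromo-2,3-dihydro-1,4-benzodioxine
Conditions: CuI (10 mol %), 3,4,7,8-tetramethyl-1,10-phenanthroline (20 mol %), Cs2CO3, toluene, 110 °C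
Reagents that add atoms: none
Why: intramolecular Ullmann-type copper-catalysed O-arylation at the ortho C–I bond (more reactive than the para C–Br bond and the only one within reach) closes the dioxane ring at an arene carbon, so both stereocentres are retained and the trans ring should result.

Step 7
Reactants: 12 the bromobenzodioxane; 13 2-(benzyloxy)-N-methoxy-N-methylacetamide
Product: 15 2-(benzyloxy)-1-{(2S,3S)-3-[4-(benzyloxy)-3-methoxyphenyl]-2-[(benzyloxy)methyl]-2,3-dihydro-1,4-benzodioxin-6-yl}ethan-1-one, via aryllithium 14 (not isolated)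
Conditions: n-BuLi, THF, −78 °C; then 13, −78 → 0 °C; aq NH4Cl
Reagents that add atoms: none
Why: bromine–lithium exchange followed by Weinreb ketone synthesis, where the chelated tetrahedral adduct should prevent over-addition and release the α-benzyloxy ketone only on work-up.

Step 8
Reactants: 15 the α-benzyloxy ketone; 16 2,4,6-trifluorobenzoyl chloride
Product: 18 2-(benzyloxy)-1-{(2S,3S)-3-[4-(benzyloxy)-3-methoxyphenyl]-2-[(benzyloxy)methyl]-2,3-dihydro-1,4-benzodioxin-6-yl}-3-(2,4,6-trifluorophenyl)propane-1,3-dione (epimers at the central carbon and enol forms), via lithium Z-enolate 17 (not isolated)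
Conditions: LiHMDS (2.2 equiv), THF, −78 °C; then 16, −78 → −40 °C; AcOH quench at −40 °C
Reagents that add atoms: none
Why: Claisen-type C-acylation of a chelated ketone lithium enolate with an aroyl chloride, in which the second equivalent of base converts the product into its diketonate and the cold acidic quench should keep the fluoroarene from reacting further.

Step 9
Reactants: 18 the 2-benzyloxy-1,3-diketone
Product: 19 3-(benzyloxy)-2-{(2S,3S)-3-[4-(benzyloxy)-3-methoxyphenyl]-2-[(benzyloxy)methyl]-2,3-dihydro-1,4-benzodioxin-6-yl}-5,7-difluoro-4H-chromen-4-one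
Conditions: K2CO3, DMF, 60 °C
Reagents that add atoms: none
Why: Carbonate removes the acidic central C–H, and the enolate oxygen on the benzodioxanyl ketone adds to an ortho C–F carbon of the trifluorobenzoyl ring to give a Meisenheimer complex stabilised by the aryl ketone carbonyl and the remaining fluorines, after which loss of fluoride restores the arene (intramolecular SNAr by addition–elimination). The closest known reaction is the base-mediated cyclisation of 1-(2-fluoroaryl)-1,3-diketones to chromones and flavones. Ring C closes by 6-exo attack of oxygen on the arene carbon, the O1–C8a bond being the last bond of the pyranone. No stereocentre is created, the stereogenic central carbon of 18 becomes sp2 C3 already bearing its oxygen, and the two benzodioxane stereocentres lie far from any acidic site. The step needs cyclisation through the correct oxygen: attack by carbon or by the trifluorobenzoyl oxygen would require a four-membered ring, and the two ortho fluorines are equivalent by symmetry. The C5 and C7 fluorines have no internal nucleophile within reach and should survive carbonate.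

Step 10
Reactants: 19 the 5,7-difluoroflavone
Product: 20 3,5,7-tris(benzyloxy)-2-{(2S,3S)-3-[4-(benzyloxy)-3-methoxyphenyl]-2-[(benzyloxy)methyl]-2,3-dihydro-1,4-benzodioxin-6-yl}-4H-chromen-4-one
Conditions: BnOH, NaH, THF, 0 → 60 °C
Reagents that add atoms: benzyl alcohol, OCc1ccccc1
Why: twofold nucleophilic aromatic substitution (SNAr) by benzyloxide at C7 and C5, which stand para and ortho to C4a and so to the C4 carbonyl that stabilises each Meisenheimer complex, while addition of alkoxide at C2 is reversible and should not lead to net change.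

Step 11
Reactants: 20 the pentabenzyl ether
Product: 21 2,3-dehydrosilybin B, 3,5,7-trihydroxy-2-[(2S,3S)-3-(4-hydroxy-3-methoxyphenyl)-2-(hydroxymethyl)-2,3-dihydro-1,4-benzodioxin-6-yl]-4H-chromen-4-one
Conditions: H2 (1 atm), Pd(OH)2/C, THF/MeOH, rt
Reagents that add atoms: none
Why: catalytic hydrogenolysis of the five O-benzyl ethers, under which the cyclic benzylic C–O bond of the benzodioxane and the flavonol C2=C3 bond are expected to survive at ambient pressure and temperature.

**Compound list**

1 | 4-bromo-2-iodophenol | Oc1ccc(Br)cc1I | starting material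
2 | bromoacetic acid | OC(=O)CBr | starting material
3 | (4-bromo-2-iodophenoxy)acetic acid | OC(=O)COc1ccc(Br)cc1I | intermediate
4 | (R)-4-benzyl-1,3-oxazolidin-2-one | O=C1N[C@H](Cc2ccccc2)CO1 | starting material
5 | (4-bromo-2-iodophenoxy)acetic pivalic anhydride | CC(C)(C)C(=O)OC(=O)COc1ccc(Br)cc1I | intermediate
6 | (R)-4-benzyl-3-[(4-bromo-2-iodophenoxy)acetyl]-1,3-oxazolidin-2-one | O=C(COc1ccc(Br)cc1I)N1[C@H](Cc2ccccc2)COC1=O | intermediate
7 | 4-(benzyloxy)-3-methoxybenzaldehyde | COc1cc(C=O)ccc1OCc1ccccc1 | starting material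
8 | (Z)-dibutylboron enolate of 6 | CCCCB(CCCC)O/C(=C\Oc1ccc(Br)cc1I)N1[C@H](Cc2ccccc2)COC1=O | intermediate
9 | (R)-4-benzyl-3-{(2R,3S)-3-[4-(benzyloxy)-3-methoxyphenyl]-2-(4-bromo-2-iodophenoxy)-3-hydroxypropanoyl}-1,3-oxazolidin-2-one | COc1cc([C@H](O)[C@H](C(=O)N2[C@H](Cc3ccccc3)COC2=O)Oc2ccc(Br)cc2I)ccc1OCc1ccccc1 | intermediate
10 | (1S,2S)-1-[4-(benzyloxy)-3-methoxyphenyl]-2-(4-bromo-2-iodophenoxy)propane-1,3-diol | COc1cc([C@H](O)[C@H](CO)Oc2ccc(Br)cc2I)ccc1OCc1ccccc1 | intermediate
11 | (1S,2S)-3-(benzyloxy)-1-[4-(benzyloxy)-3-methoxyphenyl]-2-(4-bromo-2-iodophenoxy)propan-1-ol | COc1cc([C@H](O)[C@H](COCc2ccccc2)Oc2ccc(Br)cc2I)ccc1OCc1ccccc1 | intermediate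
12 | (2S,3S)-3-[4-(benzyloxy)-3-methoxyphenyl]-2-[(benzyloxy)methyl]-6-bromo-2,3-dihydro-1,4-benzodioxine | COc1cc([C@@H]2Oc3cc(Br)ccc3O[C@H]2COCc2ccccc2)ccc1OCc1ccccc1 | intermediate
13 | 2-(benzyloxy)-N-methoxy-N-methylacetamide | CON(C)C(=O)COCc1ccccc1 | starting material
14 | {(2S,3S)-3-[4-(benzyloxy)-3-methoxyphenyl]-2-[(benzyloxy)methyl]-2,3-dihydro-1,4-benzodioxin-6-yl}lithium | COc1cc([C@@H]2Oc3cc([Li])ccc3O[C@H]2COCc2ccccc2)ccc1OCc1ccccc1 | intermediate
15 | 2-(benzyloxy)-1-{(2S,3S)-3-[4-(benzyloxy)-3-methoxyphenyl]-2-[(benzyloxy)methyl]-2,3-dihydro-1,4-benzodioxin-6-yl}ethan-1-one | COc1cc([C@@H]2Oc3cc(C(=O)COCc4ccccc4)ccc3O[C@H]2COCc2ccccc2)ccc1OCc1ccccc1 | intermediate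
16 | 2,4,6-trifluorobenzoyl chloride | O=C(Cl)c1c(F)cc(F)cc1F | starting material
17 | lithium (Z)-enolate of 15 | COc1cc([C@@H]2Oc3cc(/C(O[Li])=C/OCc4ccccc4)ccc3O[C@H]2COCc2ccccc2)ccc1OCc1ccccc1 | intermediate
18 | 2-(benzyloxy)-1-{(2S,3S)-3-[4-(benzyloxy)-3-methoxyphenyl]-2-[(benzyloxy)methyl]-2,3-dihydro-1,4-benzodioxin-6-yl}-3-(2,4,6-trifluorophenyl)propane-1,3-dione | COc1cc([C@@H]2Oc3cc(C(=O)C(OCc4ccccc4)C(=O)c4c(F)cc(F)cc4F)ccc3O[C@H]2COCc2ccccc2)ccc1OCc1ccccc1 | intermediate
19 | 3-(benzyloxy)-2-{(2S,3S)-3-[4-(benzyloxy)-3-methoxyphenyl]-2-[(benzyloxy)methyl]-2,3-dihydro-1,4-benzodioxin-6-yl}-5,7-difluoro-4H-chromen-4-one | COc1cc([C@@H]2Oc3cc(-c4oc5cc(F)cc(F)c5c(=O)c4OCc4ccccc4)ccc3O[C@H]2COCc2ccccc2)ccc1OCc1ccccc1 | intermediate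
20 | 3,5,7-tris(benzyloxy)-2-{(2S,3S)-3-[4-(benzyloxy)-3-methoxyphenyl]-2-[(benzyloxy)methyl]-2,3-dihydro-1,4-benzodioxin-6-yl}-4H-chromen-4-one | COc1cc([C@@H]2Oc3cc(-c4oc5cc(OCc6ccccc6)cc(OCc6ccccc6)c5c(=O)c4OCc4ccccc4)ccc3O[C@H]2COCc2ccccc2)ccc1OCc1ccccc1 | intermediate
21 | 2,3-dehydrosilybin B | COc1cc([C@@H]2Oc3cc(-c4oc5cc(O)cc(O)c5c(=O)c4O)ccc3O[C@H]2CO)ccc1O | target

**Summary**

Total step count: 11. Longest linear sequence: 11 steps (1 to 21); compounds 2, 4, 7, 13 and 16 are commercial and enter directly.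

**Steps most likely to fail**

Step 10: exchange of the C5 fluoride may stall once the C7 benzyloxy donor has weakened the activation by the C4 carbonyl, and benzyloxide may add at C2 and open the pyranone. The fallback brings both ring-A oxygens in before ring closure. Commercial 5-fluororesorcinol is benzylated (BnBr, K2CO3, DMF) to 1,3-bis(benzyloxy)-5-fluorobenzene F1. Vilsmeier–Haack formylation (POCl3, DMF) para to one benzyloxy group should then give 2,4-bis(benzyloxy)-6-fluorobenzaldehyde F2. Setting out from ketone 15, its lithium enolate 17 is added to F2 to give the β-hydroxy ketone F3, and Dess–Martin oxidation gives the 2-benzyloxy-1,3-diketone F4. The same intramolecular fluoride displacement (Cs2CO3, DMF, 80 °C), now on the single ortho fluoride, closes ring C and returns to the route at 20.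

Step 8: O-acylation of the enolate, or consumption of the acid chloride by the amide base, may compete with C-acylation. The fallback builds the C3–C4 bond by an aldol addition, which cannot go through oxygen. Setting out from ketone 15, the lithium enolate 17 is added to commercial 2,4,6-trifluorobenzaldehyde (THF, −78 °C) to give the β-hydroxy ketone F5. Oxidation with Dess–Martin periodinane (NaHCO3, CH2Cl2) returns to the route at 18.

Step 5: discrimination between the primary and the secondary benzylic hydroxyl may be poor, with over-benzylation as a result. The fallback uses a bulky silyl group, whose preference for primary hydroxyls is reliable, and exchanges it for benzyl after ring closure. Setting out from diol 10, TBDPSCl and imidazole (CH2Cl2, 0 °C) give the primary tert-butyldiphenylsilyl ether F6. The copper-catalysed closure of step 6 gives the silyl-protected benzodioxane F7, and TBAF (THF) gives the primary alcohol F8. Benzylation of its single hydroxyl (NaH, BnBr, THF) returns to the route at 12.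

Further compounds
F1 | step 10 | 1,3-bis(benzyloxy)-5-fluorobenzene | Fc1cc(OCc2ccccc2)cc(OCc2ccccc2)c1
F2 | step 10 | 2,4-bis(benzyloxy)-6-fluorobenzaldehyde | O=Cc1c(F)cc(OCc2ccccc2)cc1OCc1ccccc1
F3 | step 10 | 2-(benzyloxy)-1-{(2S,3S)-3-[4-(benzyloxy)-3-methoxyphenyl]-2-[(benzyloxy)methyl]-2,3-dihydro-1,4-benzodioxin-6-yl}-3-[2,4-bis(benzyloxy)-6-fluorophenyl]-3-hydroxypropan-1-one | COc1cc([C@@H]2Oc3cc(C(=O)C(OCc4ccccc4)C(O)c4c(F)cc(OCc5ccccc5)cc4OCc4ccccc4)ccc3O[C@H]2COCc2ccccc2)ccc1OCc1ccccc1
F4 | step 10 | 2-(benzyloxy)-1-{(2S,3S)-3-[4-(benzyloxy)-3-methoxyphenyl]-2-[(benzyloxy)methyl]-2,3-dihydro-1,4-benzodioxin-6-yl}-3-[2,4-bis(benzyloxy)-6-fluorophenyl]propane-1,3-dione | COc1cc([C@@H]2Oc3cc(C(=O)C(OCc4ccccc4)C(=O)c4c(F)cc(OCc5ccccc5)cc4OCc4ccccc4)ccc3O[C@H]2COCc2ccccc2)ccc1OCc1ccccc1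
F5 | step 8 | 2-(benzyloxy)-1-{(2S,3S)-3-[4-(benzyloxy)-3-methoxyphenyl]-2-[(benzyloxy)methyl]-2,3-dihydro-1,4-benzodioxin-6-yl}-3-hydroxy-3-(2,4,6-trifluorophenyl)propan-1-one | COc1cc([C@@H]2Oc3cc(C(=O)C(OCc4ccccc4)C(O)c4c(F)cc(F)cc4F)ccc3O[C@H]2COCc2ccccc2)ccc1OCc1ccccc1
F6 | step 5 | (1S,2S)-1-[4-(benzyloxy)-3-methoxyphenyl]-2-(4-bromo-2-iodophenoxy)-3-[(tert-butyldiphenylsilyl)oxy]propan-1-ol | COc1cc([C@H](O)[C@H](CO[Si](c2ccccc2)(c2ccccc2)C(C)(C)C)Oc2ccc(Br)cc2I)ccc1OCc1ccccc1
F7 | step 5 | {[(2S,3S)-3-[4-(benzyloxy)-3-methoxyphenyl]-6-bromo-2,3-dihydro-1,4-benzodioxin-2-yl]methoxy}(tert-butyl)diphenylsilane | COc1cc([C@@H]2Oc3cc(Br)ccc3O[C@H]2CO[Si](c2ccccc2)(c2ccccc2)C(C)(C)C)ccc1OCc1ccccc1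
F8 | step 5 | [(2S,3S)-3-[4-(benzyloxy)-3-methoxyphenyl]-6-bromo-2,3-dihydro-1,4-benzodioxin-2-yl]methanol | COc1cc([C@@H]2Oc3cc(Br)ccc3O[C@H]2CO)ccc1OCc1ccccc1
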